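**Plan**

1. The quinone ring is numbered C1(=O), C2(OH), C3(CH3), C4(=O), C5(OH), C6(nonadecenyl). Backwards, the hydroxyls become OEt (C2) and OMe (C5), the quinone becomes a hydroquinone monosilyl ether, and the ring is cut at C3–C4.
2. Enabling feature: C4–C5–C6–C1 is the four-carbon ring of a squaric ester (C4 carbonyl, C5 methoxy carbon, C6 chain carbon, C1 carbinol carbon), and C2=C3 is a 1-ethoxypropenyl group on C1. Restoring the C1–C4 bond gives a 4-alkenylcyclobutenone.
3. Further cuts: C6–side chain (alkyllithium addition with carbonyl transposition), C1–C2 (alkenyllithium addition to dimethyl squarate), and the C5–C6 bond of the side chain (copper-catalysed coupling of a C14 Grignard reagent with a C5 bromochloride).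
4. Forward: the C19 iodide (four steps from myristelaidic acid) and the alkenylstannane (one step) are made separately and attached in turn to the squarate ring. The only new ring, the six-membered carbocycle, arises by thermal 4π opening and 6π closure; desilylation–oxidation and hydrolysis finish the synthesis.
5. Stereochemistry: the target has no stereocentre. Its E-alkene is bought with myristelaidic acid and never touched; the enol ether geometry (syn-hydrostannation) and the racemic carbinol centre vanish on aromatisation.

Key step: step 8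

Assumption: 1-ethoxyprop-1-yne is taken as a purchasable alkyne, and every intermediate with one sp3 carbon in the four-membered ring is carried as a racemate (or diastereomer mixture), because that centre is destroyed in step 8.

**Route**

Step 1
Reactants: 1 myristelaidic acid ((E)-tetradec-9-enoic acid)
Product: 2 (E)-tetradec-9-en-1-ol
Conditions: LiAlH4, THF, 0 °C to rt; aqueous NaOH work-up
Reagents that add atoms: none
Why: Hydride reduction of a carboxylic acid with LiAlH4 should give the primary alcohol and leaves the isolated E-alkene untouched.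

Step 2
Reactants: 2 (E)-tetradec-9-en-1-ol
Product: 3 (E)-14-bromotetradec-5-ene
Conditions: CBr4, PPh3, CH2Cl2, 0 °C
Reagents that add atoms: tetrabromomethane, BrC(Br)(Br)Br
Why: The Appel reaction converts a primary alcohol into the bromide under neutral conditions, so the alkene position and geometry are kept.

Step 3
Reactants: 3 (E)-14-bromotetradec-5-ene; 4 1-bromo-5-chloropentane
Product: 6 (E)-19-chlorononadec-5-ene, via Grignard reagent 5 (not isolated)
Conditions: Mg, THF, 40 °C; then 4 (1.3 equiv), Li2CuCl4 (3 mol %), THF, −10 °C to rt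
Reagents that add atoms: none
Why: Copper-catalysed (Kochi-type) coupling of a primary alkyl Grignard reagent with a primary alkyl bromide is selective for C–Br over C–Cl, so the five-carbon unit is joined and the chloride is kept as a handle.

Step 4
Reactants: 6 (E)-19-chlorononadec-5-ene
Product: 7 (E)-19-iodononadec-5-ene
Conditions: NaI, butan-2-one, reflux
Reagents that add atoms: sodium iodide, [Na+].[I-]
Why: Finkelstein exchange, driven by precipitation of NaCl, should give the primary iodide needed for clean iodine–lithium exchange.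

Step 5
Reactants: 8 1-ethoxyprop-1-yne
Product: 9 (E)-tributyl(1-ethoxyprop-1-enyl)stannane (methyl cis to ethoxy)
Conditions: Bu3SnH, Pd(PPh3)4 (2 mol %), THF, 0 °C to rt
Reagents that add atoms: tributylstannane, CCCC[SnH](CCCC)CCCC
Why: Palladium-catalysed syn-hydrostannation of a 1-alkoxyalkyne places tin on the oxygen-bearing carbon and hydrogen cis to it, which fixes the enol ether geometry.

Step 6
Reactants: 9 (E)-tributyl(1-ethoxyprop-1-enyl)stannane; 10 dimethyl squarate (3,4-dimethoxycyclobut-3-ene-1,2-dione)
Product: 13 4-[(Z)-1-ethoxyprop-1-enyl]-2,3-dimethoxy-4-(trimethylsilyloxy)cyclobut-2-en-1-one (racemic), via alkenyllithium 11 (not isolated), via lithium alkoxide 12 (not isolated)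
Conditions: n-BuLi (1.0 equiv), THF, −78 °C; then 10, THF, −78 °C; then Me3SiCl, −78 to 0 °C
Reagents that add atoms: chlorotrimethylsilane, C[Si](C)(C)Cl
Why: Tin–lithium exchange proceeds with retention, the α-alkoxyalkenyllithium adds 1,2 to one of the two equivalent squarate carbonyls, and O-silylation of the alkoxide blocks the carbinol, whose racemic centre is removed later.

Step 7
Reactants: 7 (E)-19-iodononadec-5-ene; 13 4-[(Z)-1-ethoxyprop-1-enyl]-2,3-dimethoxy-4-(trimethylsilyloxy)cyclobut-2-en-1-one
Product: 16 4-[(Z)-1-ethoxyprop-1-enyl]-2-methoxy-3-[(E)-nonadec-14-enyl]-4-(trimethylsilyloxy)cyclobut-2-en-1-one (racemic), via alkyllithium 14 (not isolated), via lithium cyclobutenolate 15 (not isolated)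
Conditions: 7, t-BuLi (2 equiv), Et2O–pentane, −78 °C; then 13, THF, −78 °C; then (CF3CO)2O (1.1 equiv), −78 °C; cold aq. NaHCO3
Reagents that add atoms: water, O
Why: Iodine–lithium exchange and 1,2-addition to the remaining carbonyl give a tertiary alkoxide whose trifluoroacetate ionises to a methoxy-stabilised cyclobutenyl cation, and hydrolysis at the distal methoxy carbon gives the 1,3-transposed enone (the known carbonyl transposition of squarate diadducts), so the carbinol carbon ends up next to the chain-bearing carbon.

Step 8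
Reactants: 16 4-[(Z)-1-ethoxyprop-1-enyl]-2-methoxy-3-[(E)-nonadec-14-enyl]-4-(trimethylsilyloxy)cyclobut-2-en-1-one
Product: 19 3-ethoxy-6-methoxy-2-methyl-5-[(E)-nonadec-14-enyl]-4-(trimethylsilyloxy)phenol, via dienylketene 17 (not isolated), via cyclohexadienone 18 (not isolated)
Conditions: toluene (0.02 M, degassed), 110 °C, Ar
Reagents that add atoms: none
Why: Heating should open the cyclobutenone by conrotatory 4π cleavage of the bond between the carbinol carbon (C1 in the quinone numbering) and the carbonyl carbon (C4), giving dienylketene 17 with the silyloxy group turned outward and the ethoxypropenyl group inward. The ketene carbon C4 then lies next to the propenyl terminus C3, and a thermal disrotatory 6π electrocyclisation forms the C3–C4 bond and closes the six-membered carbocycle as cyclohexadienone 18. Enolisation of 18 removes its only new sp3 centre, so no stereocentre is created, and gives the phenol. The closest known reaction type is the Moore-type ring expansion of 4-alkenyl-4-hydroxy- or 4-silyloxycyclobutenones to hydroquinones. The step needs inward rotation of the alkenyl group, which the strong outward preference of the oxygen donor on the carbinol carbon secures, while the substituent pattern is already fixed by the two carbonyl additions and the transposition. The remote E-alkene should be inert to neutral thermolysis.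

Step 9
Reactants: 19 3-ethoxy-6-methoxy-2-methyl-5-[(E)-nonadec-14-enyl]-4-(trimethylsilyloxy)phenol
Product: 21 2-ethoxy-5-methoxy-3-methyl-6-[(E)-nonadec-14-enyl]cyclohexa-2,5-diene-1,4-dione, via hydroquinone 20 (not isolated)
Conditions: K2CO3 (cat.), MeOH, 0 °C, Ar; then Ag2O, Na2SO4, Et2O, rt
Reagents that add atoms: none
Why: Base-catalysed methanolysis cleaves the aryl silyl ether, and Ag2O oxidises the electron-rich para-hydroquinone to the quinone without affecting the alkene (hydroquinone-to-quinone oxidation).

Step 10
Reactants: 21 2-ethoxy-5-methoxy-3-methyl-6-[(E)-nonadec-14-enyl]cyclohexa-2,5-diene-1,4-dione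
Product: 22 2,5-dihydroxy-3-methyl-6-[(E)-nonadec-14-enyl]cyclohexa-2,5-diene-1,4-dione (target)
Conditions: 2 M NaOH, EtOH, 60 °C, Ar; then 1 M HCl, 0 °C
Reagents that add atoms: sodium hydroxide, [Na+].[OH-]
Why: Both alkoxy groups are vinylogous esters of the quinone and should be displaced by hydroxide through conjugate addition–elimination (vinylogous ester saponification), and acidification then releases the dihydroxyquinone.

**Compound list**

1 | myristelaidic acid, (E)-tetradec-9-enoic acid | CCCC/C=C/CCCCCCCC(=O)O | starting material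
2 | (E)-tetradec-9-en-1-ol | CCCC/C=C/CCCCCCCCO | intermediate
3 | (E)-14-bromotetradec-5-ene | CCCC/C=C/CCCCCCCCBr | intermediate
4 | 1-bromo-5-chloropentane | ClCCCCCBr | starting material
5 | [(E)-tetradec-9-enyl]magnesium bromide | CCCC/C=C/CCCCCCCC[Mg]Br | intermediate
6 | (E)-19-chlorononadec-5-ene | CCCC/C=C/CCCCCCCCCCCCCCl | intermediate
7 | (E)-19-iodononadec-5-ene | CCCC/C=C/CCCCCCCCCCCCCI | intermediate
8 | 1-ethoxyprop-1-yne | CCOC#CC | starting material
9 | (E)-tributyl(1-ethoxyprop-1-enyl)stannane | C/C=C(\OCC)[Sn](CCCC)(CCCC)CCCC | intermediate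
10 | dimethyl squarate | COC1=C(OC)C(=O)C1=O | starting material
11 | (Z)-(1-ethoxyprop-1-enyl)lithium | C/C=C(\OCC)[Li] | intermediate
12 | lithium 1-[(Z)-1-ethoxyprop-1-enyl]-2,3-dimethoxy-4-oxocyclobut-2-en-1-olate (racemic) | COC1=C(OC)C(=O)C1(O[Li])/C(OCC)=C/C | intermediate
13 | 4-[(Z)-1-ethoxyprop-1-enyl]-2,3-dimethoxy-4-(trimethylsilyloxy)cyclobut-2-en-1-one (racemic) | COC1=C(OC)C(=O)C1(O[Si](C)(C)C)/C(OCC)=C/C | intermediate
14 | [(E)-nonadec-14-enyl]lithium | CCCC/C=C/CCCCCCCCCCCCC[Li] | intermediate
15 | lithium 4-[(Z)-1-ethoxyprop-1-enyl]-2,3-dimethoxy-1-[(E)-nonadec-14-enyl]-4-(trimethylsilyloxy)cyclobut-2-en-1-olate (diastereomer mixture) | CCCC/C=C/CCCCCCCCCCCCCC1(O[Li])C(OC)=C(OC)C1(O[Si](C)(C)C)/C(OCC)=C/C | intermediate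
16 | 4-[(Z)-1-ethoxyprop-1-enyl]-2-methoxy-3-[(E)-nonadec-14-enyl]-4-(trimethylsilyloxy)cyclobut-2-en-1-one (racemic) | CCCC/C=C/CCCCCCCCCCCCCC1=C(OC)C(=O)C1(O[Si](C)(C)C)/C(OCC)=C/C | intermediate
17 | (3E,5Z)-5-ethoxy-2-methoxy-3-[(E)-nonadec-14-enyl]-4-(trimethylsilyloxy)hepta-1,3,5-trien-1-one | CCCC/C=C/CCCCCCCCCCCCC/C(C(OC)=C=O)=C(\O[Si](C)(C)C)/C(OCC)=C/C | intermediate
18 | 5-ethoxy-2-methoxy-6-methyl-3-[(E)-nonadec-14-enyl]-4-(trimethylsilyloxy)cyclohexa-2,4-dien-1-one (racemic) | CCCC/C=C/CCCCCCCCCCCCCC1=C(OC)C(=O)C(C)C(OCC)=C1O[Si](C)(C)C | intermediate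
19 | 3-ethoxy-6-methoxy-2-methyl-5-[(E)-nonadec-14-enyl]-4-(trimethylsilyloxy)phenol | CCCC/C=C/CCCCCCCCCCCCCc1c(OC)c(O)c(C)c(OCC)c1O[Si](C)(C)C | intermediate
20 | 2-ethoxy-5-methoxy-3-methyl-6-[(E)-nonadec-14-enyl]benzene-1,4-diol | CCCC/C=C/CCCCCCCCCCCCCc1c(OC)c(O)c(C)c(OCC)c1O | intermediate
21 | 2-ethoxy-5-methoxy-3-methyl-6-[(E)-nonadec-14-enyl]cyclohexa-2,5-diene-1,4-dione | CCCC/C=C/CCCCCCCCCCCCCC1=C(OC)C(=O)C(C)=C(OCC)C1=O | intermediate
22 | 2,5-dihydroxy-3-methyl-6-[(E)-nonadec-14-enyl]cyclohexa-2,5-diene-1,4-dione | CCCC/C=C/CCCCCCCCCCCCCC1=C(O)C(=O)C(C)=C(O)C1=O | target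

**Step count**

Total: 10 steps. Longest linear sequence: 8 steps (1, 2, 3, 4, 7, 8, 9, 10).

**Steps most likely to fail**

Step 7. The anhydride quench may attack the electron-rich enol ether (C-trifluoroacetylation or protonation) or strip the silyl ether, and addition of the long alkyllithium to the hindered vinylogous ester carbonyl may be incomplete. The fallback reverses the order of the two additions so that the anhydride never meets the enol ether. It sets out from 7 and 10 (with 9 as the source of 11) and returns at 16. The alkyllithium 14 made from 7 is added to dimethyl squarate 10 and the mixture is quenched with aqueous NH4Cl to give 4-hydroxy-2,3-dimethoxy-4-[(E)-nonadec-14-enyl]cyclobut-2-en-1-one F1. Treatment with (CF3CO)2O and then methanol/2,6-lutidine traps the same kind of cation as its dimethyl ketal, 3,4,4-trimethoxy-2-[(E)-nonadec-14-enyl]cyclobut-2-en-1-one F2. The alkenyllithium 11 then adds to the only free carbonyl of F2, which lies next to the chain-bearing carbon, and a Me3SiCl quench gives [1-[(Z)-1-ethoxyprop-1-enyl]-3,4,4-trimethoxy-2-[(E)-nonadec-14-enyl]cyclobut-2-en-1-yl]oxy-trimethylsilane F3. Brief contact with moist silica gel containing a trace of oxalic acid (CH2Cl2, 0 °C) should hydrolyse the very labile vinylogous ortho ester selectively and deliver 16.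

Step 8. At the temperature the silyl ether requires, the silyl group may be lost or migrate, or the ketene may be consumed by dimerisation or adventitious nucleophiles before it cyclises. The fallback runs the ring expansion on the free carbinol, so no silyl group has to survive heating. It sets out from 16 and returns at 20. Bu4NF buffered with AcOH (THF, −20 °C) should give 4-[(Z)-1-ethoxyprop-1-enyl]-4-hydroxy-2-methoxy-3-[(E)-nonadec-14-enyl]cyclobut-2-en-1-one F4. Heating F4 in degassed toluene should send the hydroxyl outward in the same way and give hydroquinone 20 directly, which is oxidised with Ag2O as in step 9.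

Step 10. The hydrolysis may stall after the first alkoxy group, because the hydroxyquinone anion is a poor acceptor, or base-induced tautomerisation of the alkylquinone to quinone methides may lead to oligomers. The fallback cleaves the ethers at the hydroquinone oxidation level. It sets out from 19 and returns at 22. Excess BBr3 (CH2Cl2, −78 to 0 °C, kept cold to spare the alkene) should remove the methyl, ethyl and silyl groups to give 3-methyl-6-[(E)-nonadec-14-enyl]benzene-1,2,4,5-tetrol F5. Stirring F5 in wet ether under air should autoxidise it to 22.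

**Further compounds**

F1 | step 7 | 4-hydroxy-2,3-dimethoxy-4-[(E)-nonadec-14-enyl]cyclobut-2-en-1-one | CCCC/C=C/CCCCCCCCCCCCCC1(O)C(OC)=C(OC)C1=O
F2 | step 7 | 3,4,4-trimethoxy-2-[(E)-nonadec-14-enyl]cyclobut-2-en-1-one | CCCC/C=C/CCCCCCCCCCCCCC1=C(OC)C(OC)(OC)C1=O
F3 | step 7 | [1-[(Z)-1-ethoxyprop-1-enyl]-3,4,4-trimethoxy-2-[(E)-nonadec-14-enyl]cyclobut-2-en-1-yl]oxy-trimethylsilane | CCCC/C=C/CCCCCCCCCCCCCC1=C(OC)C(OC)(OC)C1(O[Si](C)(C)C)/C(OCC)=C/C
F4 | step 8 | 4-[(Z)-1-ethoxyprop-1-enyl]-4-hydroxy-2-methoxy-3-[(E)-nonadec-14-enyl]cyclobut-2-en-1-one | CCCC/C=C/CCCCCCCCCCCCCC1=C(OC)C(=O)C1(O)/C(OCC)=C/C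
F5 | step 10 | 3-methyl-6-[(E)-nonadec-14-enyl]benzene-1,2,4,5-tetrol | CCCC/C=C/CCCCCCCCCCCCCc1c(O)c(O)c(C)c(O)c1O
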